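**Retrosynthetic overview**

1. The enol ether O–C(sp2) bond is cut last: (S)-carbinol 10 and Z-alkenyl iodide 18 are joined by a stereoretentive CuI-catalysed C–O coupling, and fluoride then frees the phenol and the primary alcohol.
2. Carbinol 10 comes from chromene aldehyde 7 by MeMgBr addition, oxidation and CBS reduction, which sets the only stereocentre.
3. The strategy rests on ring A (the benzene ring of the chromene): C8a, which carries the pyran oxygen O1, is para to C6, which carries the side-chain carbon. A formyl group on C6 therefore activates a C8a–F bond, and the cis C3=C4 bond of the pyran ring serves as a Z-alkenyl tether on C4a, so O1–C8a is closed by intramolecular SNAr (5 → 7).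
4. Precursor 5 is reached in three steps from 4-fluoro-2-methoxybenzaldehyde (iodination, Sonogashira coupling, semi-hydrogenation). Iodide 18 is reached in three steps through anti-carbomagnesiation of propargyl alcohol and iodinolysis, which fixes the Z geometry.
5. Ring order: both benzene rings are bought; the pyran ring is the only ring formed (step 4).

Key step: step 4

Assumption: read from the SMILES, the carbinol carbon is S and the enol ether is Z (ether oxygen cis to CH2OH, trans to the aryl group); the route is planned for this isomer.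

**Route**

Step 1
Reactants: 1 4-fluoro-2-methoxybenzaldehyde
Product: 2 4-fluoro-5-iodo-2-methoxybenzaldehyde
Conditions: NIS (1.1 equiv), TFA, rt, dark
Reagents that add atoms: N-iodosuccinimide, O=C1CCC(=O)N1I
Why: Electrophilic aromatic iodination should go to C5, which is para to the methoxy group, ortho to fluorine and meta to the formyl group, so all three directing effects agree, whereas C3 is flanked by two substituents.

Step 2
Reactants: 2 4-fluoro-5-iodo-2-methoxybenzaldehyde; 3 2-methylbut-3-yn-2-ol
Product: 4 4-fluoro-5-(3-hydroxy-3-methylbut-1-yn-1-yl)-2-methoxybenzaldehyde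
Conditions: PdCl2(PPh3)2 (2 mol %), CuI (4 mol %), Et3N, THF, rt
Reagents that add atoms: none
Why: Sonogashira coupling of an aryl iodide with a terminal alkyne runs at room temperature and tolerates the aldehyde, the aryl fluoride and the free tertiary alcohol.

Step 3
Reactants: 4 4-fluoro-5-(3-hydroxy-3-methylbut-1-yn-1-yl)-2-methoxybenzaldehyde
Product: 5 4-fluoro-5-[(Z)-3-hydroxy-3-methylbut-1-en-1-yl]-2-methoxybenzaldehyde
Conditions: H2 (1 atm), Pd/CaCO3–Pb(OAc)2, quinoline, EtOAc, rt, stopped after one equivalent of H2
Reagents that add atoms: none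
Why: Lindlar semi-hydrogenation delivers both hydrogen atoms to one face of the adsorbed alkyne and should stop at the Z-alkene, which places the tertiary hydroxyl group within reach of the C–F carbon; the poisoned catalyst should not reduce the aldehyde or the aryl fluoride.

Step 4
Reactants: 5 4-fluoro-5-[(Z)-3-hydroxy-3-methylbut-1-en-1-yl]-2-methoxybenzaldehyde
Product: 7 7-methoxy-2,2-dimethyl-2H-chromene-6-carbaldehyde, via potassium alkoxide 6 (not isolated)
Conditions: KOtBu (1.1 equiv), THF–DMF (5:1), 0.02 M, 0 °C → rt
Reagents that add atoms: none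
Why: KOtBu converts the tertiary allylic alcohol into potassium alkoxide 6, whose oxygen is held beside the fluorine-bearing carbon (the future C8a) by the cis alkene and by the gem-dimethyl group. The alkoxide adds to that carbon to give a Meisenheimer complex whose negative charge is delocalised through ring A onto the oxygen of the para formyl group, and loss of fluoride restores aromaticity; this is an addition–elimination SNAr, and the closest known reaction type is the intramolecular etherification of fluoroarenes activated by an ortho or para carbonyl group. The pyran ring is closed by formation of the O1–C8a bond in a six-membered, 6-exo-type attack of oxygen on an aromatic sp2 carbon. No stereocentre is formed. The step needs chemoselectivity for the C–F carbon over the formyl carbon and over intermolecular attack by tert-butoxide: alkoxide addition to the non-enolisable aldehyde is reversible and unproductive whereas fluoride loss is irreversible, and the tether together with high dilution should make ring closure faster than any bimolecular displacement. Regiochemistry is not in question, because the ring carries a single fluoride and the oxygen can reach only that carbon.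

Step 5
Reactants: 7 7-methoxy-2,2-dimethyl-2H-chromene-6-carbaldehyde
Product: 8 rac-1-(7-methoxy-2,2-dimethyl-2H-chromen-6-yl)ethan-1-ol
Conditions: MeMgBr (1.3 equiv), THF, −20 °C → 0 °C; sat. aq NH4Cl
Reagents that add atoms: methylmagnesium bromide, C[Mg]Br
Why: Grignard addition to the aryl aldehyde gives the secondary benzylic alcohol as a racemate, which is acceptable because the centre is erased in step 6 and set in step 7; the buffered work-up avoids ionisation of the electron-rich benzylic alcohol.

Step 6
Reactants: 8 rac-1-(7-methoxy-2,2-dimethyl-2H-chromen-6-yl)ethan-1-ol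
Product: 9 1-(7-methoxy-2,2-dimethyl-2H-chromen-6-yl)ethan-1-one
Conditions: MnO2 (activated, 15 equiv), CH2Cl2, rt
Reagents that add atoms: none
Why: MnO2 oxidation is selective for benzylic alcohols under neutral heterogeneous conditions and should leave the C3=C4 bond of the chromene untouched.

Step 7
Reactants: 9 1-(7-methoxy-2,2-dimethyl-2H-chromen-6-yl)ethan-1-one
Product: 10 (S)-1-(7-methoxy-2,2-dimethyl-2H-chromen-6-yl)ethan-1-ol
Conditions: (R)-2-methyl-CBS-oxazaborolidine (0.2 equiv), catecholborane (1.6 equiv), toluene, −78 °C → −40 °C; MeOH, then aq NaOH wash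
Reagents that add atoms: none
Why: In the CBS reduction the (R)-oxazaborolidine binds the ketone with the large aryl group away from the catalyst and directs hydride to the Re face, which gives the S carbinol, while catecholborane at low temperature should not hydroborate the C3=C4 bond.

Step 8
Reactants: 11 2-bromo-5-methylphenol
Product: 12 (2-bromo-5-methylphenoxy)triisopropylsilane
Conditions: TIPSCl (1.2 equiv), imidazole (2.5 equiv), DMF, rt
Reagents that add atoms: triisopropylsilyl chloride, CC(C)[Si](Cl)(C(C)C)C(C)C
Why: Imidazole-promoted silylation of the phenol installs a bulky silyl ether that should resist oxygen-to-carbon silyl migration in the ortho-metalated arene of step 9 and the carbonate base of step 11, yet is cleaved by fluoride in step 12.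

Step 9
Reactants: 12 (2-bromo-5-methylphenoxy)triisopropylsilane; 13 propargyl alcohol
Product: 17 (Z)-3-iodo-2-[4-methyl-2-(triisopropylsilyloxy)phenyl]prop-2-en-1-ol, via aryl Grignard reagent 14 (not isolated), via bromomagnesium propargyl alkoxide 15 (not isolated), via chelated alkenylmagnesium bromide 16 (not isolated)
Conditions: Mg, THF, 40 °C; then 13 (0.4 equiv relative to 12), CuI (10 mol % on 13), 0 °C → rt; then I2 (2 equiv on 13), THF, −20 °C → 0 °C; aq NH4Cl/Na2S2O3
Reagents that add atoms: iodine, II
Why: In this hydroxyl-directed, CuI-catalysed anti-carbomagnesiation the first equivalent of 14 deprotonates the alcohol and the second delivers the aryl group to C2 while magnesium ends on C3 cis to the CH2O group in a five-membered chelate, so iodinolysis with retention should give the iodide with iodine cis to CH2OH, the geometry required in the target.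

Step 10
Reactants: 17 (Z)-3-iodo-2-[4-methyl-2-(triisopropylsilyloxy)phenyl]prop-2-en-1-ol
Product: 18 tert-butyl{[(Z)-3-iodo-2-[4-methyl-2-(triisopropylsilyloxy)phenyl]prop-2-en-1-yl]oxy}dimethylsilane
Conditions: TBSCl (1.2 equiv), imidazole (2 equiv), CH2Cl2, 0 °C → rt
Reagents that add atoms: tert-butyldimethylsilyl chloride, CC(C)(C)[Si](C)(C)Cl
Why: Silylation of the primary alcohol removes a competing alkoxide nucleophile from the copper coupling and leaves the alkenyl iodide unchanged.

Step 11
Reactants: 10 (S)-1-(7-methoxy-2,2-dimethyl-2H-chromen-6-yl)ethan-1-ol; 18 tert-butyl{[(Z)-3-iodo-2-[4-methyl-2-(triisopropylsilyloxy)phenyl]prop-2-en-1-yl]oxy}dimethylsilane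
Product: 19 tert-butyl{[(Z)-3-{[(1S)-1-(7-methoxy-2,2-dimethyl-2H-chromen-6-yl)ethyl]oxy}-2-[4-methyl-2-(triisopropylsilyloxy)phenyl]prop-2-en-1-yl]oxy}dimethylsilane
Conditions: 18 (1.3 equiv), CuI (10 mol %), 3,4,7,8-tetramethyl-1,10-phenanthroline (20 mol %), Cs2CO3 (1.5 equiv), toluene, 80 °C, Ar
Reagents that add atoms: none
Why: The Ullmann-type copper-catalysed C–O coupling of an aliphatic alcohol with an alkenyl iodide goes with retention of alkene geometry and does not break the C–O bond at the carbinol carbon, so both the S centre and the Z geometry should be carried into 19; iodine sits trans to the silyloxyaryl group, so a benzofuran cannot form even if that silyl group is lost.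

Step 12
Reactants: 19 tert-butyl{[(Z)-3-{[(1S)-1-(7-methoxy-2,2-dimethyl-2H-chromen-6-yl)ethyl]oxy}-2-[4-methyl-2-(triisopropylsilyloxy)phenyl]prop-2-en-1-yl]oxy}dimethylsilane
Product: 20 2-[(Z)-3-hydroxy-1-{[(1S)-1-(7-methoxy-2,2-dimethyl-2H-chromen-6-yl)ethyl]oxy}prop-1-en-2-yl]-5-methylphenol (CNP0279099.1)
Conditions: Bu4NF (2.5 equiv), THF, 0 °C → rt; pH 7 phosphate buffer; chromatography on Et3N-deactivated silica
Reagents that add atoms: none
Why: Fluoride-mediated desilylation cleaves the aryl triisopropylsilyl ether and the primary tert-butyldimethylsilyl ether without acid, so the enol ether, the ionisable benzylic ether and the S centre should survive, and the neutral work-up avoids acid-catalysed addition of the free phenol to the enol ether.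

**Compound list**

1 | 4-fluoro-2-methoxybenzaldehyde | COc1cc(F)ccc1C=O | starting material
2 | 4-fluoro-5-iodo-2-methoxybenzaldehyde | COc1cc(F)c(I)cc1C=O | intermediate
3 | 2-methylbut-3-yn-2-ol | CC(C)(O)C#C | starting material
4 | 4-fluoro-5-(3-hydroxy-3-methylbut-1-yn-1-yl)-2-methoxybenzaldehyde | COc1cc(F)c(C#CC(C)(C)O)cc1C=O | intermediate
5 | 4-fluoro-5-[(Z)-3-hydroxy-3-methylbut-1-en-1-yl]-2-methoxybenzaldehyde | COc1cc(F)c(/C=C\C(C)(C)O)cc1C=O | intermediate
6 | potassium (Z)-4-(2-fluoro-5-formyl-4-methoxyphenyl)-2-methylbut-3-en-2-olate | COc1cc(F)c(/C=C\C(C)(C)[O-])cc1C=O.[K+] | intermediate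
7 | 7-methoxy-2,2-dimethyl-2H-chromene-6-carbaldehyde | COc1cc2OC(C)(C)C=Cc2cc1C=O | intermediate
8 | rac-1-(7-methoxy-2,2-dimethyl-2H-chromen-6-yl)ethan-1-ol | COc1cc2OC(C)(C)C=Cc2cc1C(C)O | intermediate
9 | 1-(7-methoxy-2,2-dimethyl-2H-chromen-6-yl)ethan-1-one | COc1cc2OC(C)(C)C=Cc2cc1C(C)=O | intermediate
10 | (S)-1-(7-methoxy-2,2-dimethyl-2H-chromen-6-yl)ethan-1-ol | COc1cc2OC(C)(C)C=Cc2cc1[C@H](C)O | intermediate
11 | 2-bromo-5-methylphenol | Cc1ccc(Br)c(O)c1 | starting material
12 | (2-bromo-5-methylphenoxy)triisopropylsilane | Cc1ccc(Br)c(O[Si](C(C)C)(C(C)C)C(C)C)c1 | intermediate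
13 | propargyl alcohol | OCC#C | starting material
14 | [4-methyl-2-(triisopropylsilyloxy)phenyl]magnesium bromide | Cc1ccc([Mg]Br)c(O[Si](C(C)C)(C(C)C)C(C)C)c1 | intermediate
15 | bromomagnesium prop-2-yn-1-olate | C#CCO[Mg]Br | intermediate
16 | chelated (Z)-alkenylmagnesium bromide, bromomagnesium alkoxide of (Z)-3-(bromomagnesio)-2-[4-methyl-2-(triisopropylsilyloxy)phenyl]prop-2-en-1-ol | Br[Mg]/C=C(\CO[Mg]Br)c1ccc(C)cc1O[Si](C(C)C)(C(C)C)C(C)C | intermediate
17 | (Z)-3-iodo-2-[4-methyl-2-(triisopropylsilyloxy)phenyl]prop-2-en-1-ol | I/C=C(\CO)c1ccc(C)cc1O[Si](C(C)C)(C(C)C)C(C)C | intermediate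
18 | tert-butyl{[(Z)-3-iodo-2-[4-methyl-2-(triisopropylsilyloxy)phenyl]prop-2-en-1-yl]oxy}dimethylsilane | I/C=C(\CO[Si](C)(C)C(C)(C)C)c1ccc(C)cc1O[Si](C(C)C)(C(C)C)C(C)C | intermediate
19 | tert-butyl{[(Z)-3-{[(1S)-1-(7-methoxy-2,2-dimethyl-2H-chromen-6-yl)ethyl]oxy}-2-[4-methyl-2-(triisopropylsilyloxy)phenyl]prop-2-en-1-yl]oxy}dimethylsilane | COc1cc2OC(C)(C)C=Cc2cc1[C@H](C)O/C=C(\CO[Si](C)(C)C(C)(C)C)c1ccc(C)cc1O[Si](C(C)C)(C(C)C)C(C)C | intermediate
20 | 2-[(Z)-3-hydroxy-1-{[(1S)-1-(7-methoxy-2,2-dimethyl-2H-chromen-6-yl)ethyl]oxy}prop-1-en-2-yl]-5-methylphenol | COc1cc2c(cc1[C@H](C)O/C=C(\CO)c1ccc(C)cc1O)C=CC(C)(C)O2 | target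

**Step count**

Total: 12 steps. Longest linear sequence: 9 steps (steps 1–7, 11 and 12); the side branch is steps 8–10.

**Steps most likely to fail, with fallbacks**

Step 11. C–O bond formation at the β,β-disubstituted alkenyl iodide with a hindered secondary alkoxide may be slow. Side processes could then take over at 80 °C: base-induced loss of the aryl silyl ether, reduction of the C–I bond, or dehydrogenation of the copper alkoxide to ketone 9 with erosion of enantiopurity. The fallback reverses the polarity of the alkenyl partner and runs at room temperature without carbonate. It sets out from 18, which is converted by Miyaura borylation (B2pin2, PdCl2(PPh3)2, PPh3, KOPh, toluene, 50 °C, retention of geometry) into tert-butyldimethyl{[(Z)-2-[4-methyl-2-(triisopropylsilyloxy)phenyl]-3-(4,4,5,5-tetramethyl-1,3,2-dioxaborolan-2-yl)prop-2-en-1-yl]oxy}silane F1. A Chan–Lam oxidative coupling of 10 with an excess of this boronate (Cu(OAc)2, Et3N, 4 Å molecular sieves, CH2Cl2, air, rt) should then give the enol ether with retention at both the alkene and the carbinol carbon, and the route is rejoined at 19.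

Step 9. The silyl group may migrate from oxygen to the metalated ortho carbon of the arylmagnesium reagent, or transfer of the bulky ortho-substituted aryl group to the alkyne may be sluggish, so that mainly protonated arene is recovered. The fallback carries the phenol through the organometallic stage as a small, chelating acetal and silylates afterwards. It sets out from 11, which is protected (MOMCl, iPr2NEt, CH2Cl2) as 1-bromo-2-(methoxymethoxy)-4-methylbenzene F2. Magnesium insertion in THF gives [2-(methoxymethoxy)-4-methylphenyl]magnesium bromide F3. CuI-catalysed addition to alkoxide 15, formed from 13, gives the chelated alkenylmagnesium bromide, bromomagnesium alkoxide of (Z)-3-(bromomagnesio)-2-[2-(methoxymethoxy)-4-methylphenyl]prop-2-en-1-ol F4, and iodinolysis gives (Z)-3-iodo-2-[2-(methoxymethoxy)-4-methylphenyl]prop-2-en-1-ol F5. Acetal cleavage (HCl, MeOH, rt), which the alkenyl iodide tolerates, gives 2-[(Z)-3-hydroxy-1-iodoprop-1-en-2-yl]-5-methylphenol F6. TIPSCl with Et3N in CH2Cl2 at 0 °C should silylate the more acidic phenol in preference to the primary alcohol, and the route is rejoined at 17.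

Step 4. The alkoxide may be intercepted by the formyl group, with hydride transfer from the hemiacetal alkoxide (Tishchenko- or Cannizzaro-type disproportionation), or tert-butoxide may displace fluoride intermolecularly before the ring closes. The fallback masks the aldehyde as a hindered imine, which still accepts the charge of the Meisenheimer complex at the para position but does not undergo hydride-transfer chemistry. It sets out from 5, which is condensed with tert-butylamine (MgSO4, CH2Cl2, rt) to give (Z)-4-{2-fluoro-5-[(E)-(tert-butylimino)methyl]-4-methoxyphenyl}-2-methylbut-3-en-2-ol F7. The same intramolecular SNAr (KOtBu, THF–DMF, rt → 50 °C) should give (E)-N-tert-butyl-1-(7-methoxy-2,2-dimethyl-2H-chromen-6-yl)methanimine F8. Mild hydrolysis (aqueous citric acid, THF, rt) returns the aldehyde, and the route is rejoined at 7.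

**Further compounds**

F1 | step 11 | tert-butyldimethyl{[(Z)-2-[4-methyl-2-(triisopropylsilyloxy)phenyl]-3-(4,4,5,5-tetramethyl-1,3,2-dioxaborolan-2-yl)prop-2-en-1-yl]oxy}silane | CC1(C)OB(/C=C(\CO[Si](C)(C)C(C)(C)C)c2ccc(C)cc2O[Si](C(C)C)(C(C)C)C(C)C)OC1(C)C
F2 | step 9 | 1-bromo-2-(methoxymethoxy)-4-methylbenzene | Cc1ccc(Br)c(OCOC)c1
F3 | step 9 | [2-(methoxymethoxy)-4-methylphenyl]magnesium bromide | Cc1ccc([Mg]Br)c(OCOC)c1
F4 | step 9 | chelated alkenylmagnesium bromide, bromomagnesium alkoxide of (Z)-3-(bromomagnesio)-2-[2-(methoxymethoxy)-4-methylphenyl]prop-2-en-1-ol | Br[Mg]/C=C(\CO[Mg]Br)c1ccc(C)cc1OCOC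
F5 | step 9 | (Z)-3-iodo-2-[2-(methoxymethoxy)-4-methylphenyl]prop-2-en-1-ol | I/C=C(\CO)c1ccc(C)cc1OCOC
F6 | step 9 | 2-[(Z)-3-hydroxy-1-iodoprop-1-en-2-yl]-5-methylphenol | I/C=C(\CO)c1ccc(C)cc1O
F7 | step 4 | (Z)-4-{2-fluoro-5-[(E)-(tert-butylimino)methyl]-4-methoxyphenyl}-2-methylbut-3-en-2-ol | COc1cc(F)c(/C=C\C(C)(C)O)cc1/C=N/C(C)(C)C
F8 | step 4 | (E)-N-tert-butyl-1-(7-methoxy-2,2-dimethyl-2H-chromen-6-yl)methanimine | COc1cc2OC(C)(C)C=Cc2cc1/C=N/C(C)(C)C
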